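**Plan**

1. Retrosynthetic cuts, in order: the gallate ester C–O at O3′ of ring B; the O1–C8a aryl ether of ring C; the C2–C1′ bond (ring B onto a C2 carbonyl); the C3–C4 bond (glycolate enolate onto a ring A benzyl bromide).
2. Forward: ring A benzyl bromide plus chiral glycolate (C3–C4), then ring B aryllithium (C2–C1′), then ring C by O1–C8a closure, then the 3′-phenol alone is freed and galloylated, then all benzyl ethers are removed.
3. Enabling feature: in ring A, C8 bears only H and lies beside the C7 oxygen, while C8a is meta to both oxygens yet adjacent to C4a, which carries the C4–C3–C2 chain ending in the C2 hydroxyl. An aryne across C8–C8a, made from a C8 chloride, is captured at C8a by that alkoxide, and C8 ends as C–H.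
4. Stereochemistry: C3 (S) from the (R)-4-benzyloxazolidinone auxiliary; C2 (R) from chelation-controlled reduction of the α-benzyloxy ketone (1,2-anti, hence 2,3-trans); the ring closure breaks no bond at C2 or C3.
5. O3′ travels as a MOM ether and O4′ as a benzyl ether, so that the ester can form at O3′ only.

Key step: step 11

Remark: the target is taken as the 3′-O-galloyl ester, (2R,3S), 2,3-trans, with O4′ free; compounds 1, 5, 9, 10 and 24 are assumed to be purchasable.

**Route**

Step 1
Reactants: 1 2-(benzyloxy)-5-bromobenzaldehyde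
Product: 3 2-(benzyloxy)-5-bromophenol, via aryl formate 2 (not isolated)
Conditions: mCPBA, CH2Cl2, rt; then K2CO3 (cat.), MeOH, rt
Reagents that add atoms: mCPBA, O=C(OO)c1cccc(Cl)c1
Why: Baeyer–Villiger oxidation of an ortho-alkoxybenzaldehyde should proceed with migration of the electron-rich aryl group to the formate, which methanol cleaves to the phenol that becomes O3′.

Step 2
Reactants: 3 2-(benzyloxy)-5-bromophenol
Product: 4 1-(benzyloxy)-4-bromo-2-(methoxymethoxy)benzene
Conditions: MOMCl, i-Pr2NEt, CH2Cl2, 0 °C to rt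
Reagents that add atoms: chloromethyl methyl ether, COCCl
Why: O-alkylation of the phenol (Williamson type) should install a MOM acetal, which tolerates organolithium and lithium amide bases and is later removed by dilute acid while benzyl ethers stay.

Step 3
Reactants: 5 5-chloro-2,4-dihydroxybenzaldehyde
Product: 6 2,4-bis(benzyloxy)-5-chlorobenzaldehyde
Conditions: BnBr, K2CO3, DMF, 60 °C
Reagents that add atoms: benzyl bromide, BrCc1ccccc1
Why: Williamson etherification should benzylate both phenols; the chlorine, at the future C8, is where electrophilic substitution of the resorcinol ring places it.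

Step 4
Reactants: 6 2,4-bis(benzyloxy)-5-chlorobenzaldehyde
Product: 7 [2,4-bis(benzyloxy)-5-chlorophenyl]methanol
Conditions: NaBH4, THF/MeOH, 0 °C
Reagents that add atoms: none
Why: Borohydride reduction of an aryl aldehyde to the benzylic alcohol is routine and leaves aryl chloride and benzyl ethers alone.

Step 5
Reactants: 7 [2,4-bis(benzyloxy)-5-chlorophenyl]methanol
Product: 8 1,5-bis(benzyloxy)-2-(bromomethyl)-4-chlorobenzene
Conditions: PBr3, CH2Cl2, 0 °C; used at once
Reagents that add atoms: phosphorus tribromide, BrP(Br)Br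
Why: Bromination of the benzylic alcohol through its phosphite ester (SN2) should give the bromide, and the chlorine blocks the ring position at which such electron-rich benzyl bromides usually self-alkylate.

Step 6
Reactants: 9 (4R)-4-benzyl-1,3-oxazolidin-2-one; 10 (benzyloxy)acetyl chloride
Product: 12 (4R)-4-benzyl-3-[(benzyloxy)acetyl]-1,3-oxazolidin-2-one, via lithium oxazolidinide 11 (not isolated)
Conditions: n-BuLi, THF, −78 °C; then 10, −78 to 0 °C
Reagents that add atoms: none
Why: N-acylation of the lithiated oxazolidinone by an acid chloride is the standard way to load the auxiliary.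

Step 7
Reactants: 12 (4R)-4-benzyl-3-[(benzyloxy)acetyl]-1,3-oxazolidin-2-one; 8 1,5-bis(benzyloxy)-2-(bromomethyl)-4-chlorobenzene
Product: 14 (4R)-4-benzyl-3-[(2S)-2-(benzyloxy)-3-[2,4-bis(benzyloxy)-5-chlorophenyl]propanoyl]-1,3-oxazolidin-2-one, via sodium enolate 13 (not isolated)
Conditions: NaN(SiMe3)2, THF, −78 °C; then 8, −78 to −40 °C
Reagents that add atoms: none
Why: Auxiliary-controlled glycolate alkylation: the chelated Z enolate should be alkylated by the benzylic bromide on the face opposite the C4 benzyl group of the (R)-oxazolidinone, which sets the (S) centre that becomes C3.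

Step 8
Reactants: 14 (4R)-4-benzyl-3-[(2S)-2-(benzyloxy)-3-[2,4-bis(benzyloxy)-5-chlorophenyl]propanoyl]-1,3-oxazolidin-2-one
Product: 15 (2S)-2-(benzyloxy)-3-[2,4-bis(benzyloxy)-5-chlorophenyl]-N-methoxy-N-methylpropanamide
Conditions: MeONHMe·HCl, Me3Al, CH2Cl2, −10 °C to rt; aqueous potassium sodium tartrate
Reagents that add atoms: N,O-dimethylhydroxylamine hydrochloride, CNOC.Cl
Why: Weinreb amide formation by aminolysis with Me(Cl)Al–N(OMe)Me should cleave the exocyclic acyl–N bond and release the auxiliary, and the non-basic reagent leaves the α-centre untouched.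

Step 9
Reactants: 4 1-(benzyloxy)-4-bromo-2-(methoxymethoxy)benzene; 15 (2S)-2-(benzyloxy)-3-[2,4-bis(benzyloxy)-5-chlorophenyl]-N-methoxy-N-methylpropanamide
Product: 18 (2S)-2-(benzyloxy)-1-[4-(benzyloxy)-3-(methoxymethoxy)phenyl]-3-[2,4-bis(benzyloxy)-5-chlorophenyl]propan-1-one, via aryllithium 16 (not isolated), via lithium hemiaminal 17 (not isolated)
Conditions: 4, n-BuLi, THF, −78 °C; then 15, −78 to −40 °C; aq. NH4Cl
Reagents that add atoms: none
Why: Bromine–lithium exchange followed by single addition of the aryllithium to the Weinreb amide, whose chelated tetrahedral adduct survives until the quench, should give the aryl ketone and the C2–C1′ bond; the ring A chloride does not exchange.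

Step 10
Reactants: 18 (2S)-2-(benzyloxy)-1-[4-(benzyloxy)-3-(methoxymethoxy)phenyl]-3-[2,4-bis(benzyloxy)-5-chlorophenyl]propan-1-one
Product: 19 (1R,2S)-2-(benzyloxy)-1-[4-(benzyloxy)-3-(methoxymethoxy)phenyl]-3-[2,4-bis(benzyloxy)-5-chlorophenyl]propan-1-ol
Conditions: Zn(BH4)2, Et2O, −30 to 0 °C
Reagents that add atoms: none
Why: Chelation-controlled reduction (Cram chelate model): zinc bridges the carbonyl and the α-benzyloxy oxygen and hydride arrives on the face away from the CH2Ar group, which should give the 1,2-anti alcohol with (R) at the future C2.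

Step 11
Reactants: 19 (1R,2S)-2-(benzyloxy)-1-[4-(benzyloxy)-3-(methoxymethoxy)phenyl]-3-[2,4-bis(benzyloxy)-5-chlorophenyl]propan-1-ol
Product: 22 (2R,3S)-3,5,7-tris(benzyloxy)-2-[4-(benzyloxy)-3-(methoxymethoxy)phenyl]chromane, via aryne 20 (not isolated), via C8 aryllithium 21 (not isolated)
Conditions: lithium 2,2,6,6-tetramethylpiperidide (3.5 equiv), THF, −78 °C to rt; aq. NH4Cl
Reagents that add atoms: none
Why: The amide base should form the C2–OLi alkoxide and remove the C8a hydrogen next to the C8 chlorine; loss of LiCl gives aryne 20 across C8–C8a, the alkoxide oxygen adds to C8a (6-exo-dig) and the C8 aryllithium 21 is protonated on quench, so chlorine leaves C8 and oxygen enters at C8a (cine substitution). The closest known reaction type is the aryne (elimination–addition) cyclisation of halobenzenes carrying a tethered alkoxide, which gives chromans and dihydrobenzofurans. Ring C is the only ring closed and no stereocentre is formed: C2 and C3 keep the configuration of 19 because neither C–O bond is broken. The site of addition is secured twice: the chain on C4a can reach only C8a, and the C7 benzyloxy group beside C8 polarises the triple bond so that a nucleophile adds to the distal carbon C8a while the charge develops at C8 next to the inductively withdrawing oxygen. Closure to a five-membered ring is excluded because O3 is benzylated, and lithiation at C6–H between the two benzyloxy groups is reversible and leads nowhere, whereas loss of LiCl is irreversible.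

Step 12
Reactants: 22 (2R,3S)-3,5,7-tris(benzyloxy)-2-[4-(benzyloxy)-3-(methoxymethoxy)phenyl]chromane
Product: 23 2-(benzyloxy)-5-[(2R,3S)-3,5,7-tris(benzyloxy)chroman-2-yl]phenol
Conditions: HCl (1.25 M in MeOH), THF, 0 °C to rt
Reagents that add atoms: none
Why: Acid-catalysed acetal exchange should remove the MOM group alone, since benzyl ethers are inert to dilute acid at this temperature, and it frees only the 3′-phenol.

Step 13
Reactants: 23 2-(benzyloxy)-5-[(2R,3S)-3,5,7-tris(benzyloxy)chroman-2-yl]phenol; 24 3,4,5-tris(benzyloxy)benzoic acid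
Product: 25 2-(benzyloxy)-5-[(2R,3S)-3,5,7-tris(benzyloxy)chroman-2-yl]phenyl 3,4,5-tris(benzyloxy)benzoate
Conditions: DCC, DMAP (cat.), CH2Cl2, rt
Reagents that add atoms: none
Why: Steglich esterification should acylate the 3′-phenol, the only free hydroxyl in 23, so the galloyl group can go nowhere else.

Step 14
Reactants: 25 2-(benzyloxy)-5-[(2R,3S)-3,5,7-tris(benzyloxy)chroman-2-yl]phenyl 3,4,5-tris(benzyloxy)benzoate
Product: 26 target
Conditions: H2 (1 atm), Pd(OH)2 on carbon, THF/MeOH, rt; filtration, no base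
Reagents that add atoms: none
Why: Hydrogenolysis should cleave all seven benzyl ethers (two on ring A, one at O3, one at O4′, three on the gallate) while the aryl ester and the cyclic benzylic ether of ring C persist under neutral conditions.

**Compound list**

1 | 2-(benzyloxy)-5-bromobenzaldehyde | O=Cc1cc(Br)ccc1OCc1ccccc1 | starting material
2 | 2-(benzyloxy)-5-bromophenyl formate (aryl formate) | O=COc1cc(Br)ccc1OCc1ccccc1 | intermediate
3 | 2-(benzyloxy)-5-bromophenol | Oc1cc(Br)ccc1OCc1ccccc1 | intermediate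
4 | 1-(benzyloxy)-4-bromo-2-(methoxymethoxy)benzene | COCOc1cc(Br)ccc1OCc1ccccc1 | intermediate
5 | 5-chloro-2,4-dihydroxybenzaldehyde | O=Cc1cc(Cl)c(O)cc1O | starting material
6 | 2,4-bis(benzyloxy)-5-chlorobenzaldehyde | O=Cc1cc(Cl)c(OCc2ccccc2)cc1OCc1ccccc1 | intermediate
7 | [2,4-bis(benzyloxy)-5-chlorophenyl]methanol | OCc1cc(Cl)c(OCc2ccccc2)cc1OCc1ccccc1 | intermediate
8 | 1,5-bis(benzyloxy)-2-(bromomethyl)-4-chlorobenzene | BrCc1cc(Cl)c(OCc2ccccc2)cc1OCc1ccccc1 | intermediate
9 | (4R)-4-benzyl-1,3-oxazolidin-2-one | O=C1OC[C@@H](Cc2ccccc2)N1 | starting material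
10 | (benzyloxy)acetyl chloride | O=C(Cl)COCc1ccccc1 | starting material
11 | lithium (4R)-4-benzyl-2-oxo-1,3-oxazolidin-3-ide (lithium oxazolidinide) | O=C1OC[C@@H](Cc2ccccc2)N1[Li] | intermediate
12 | (4R)-4-benzyl-3-[(benzyloxy)acetyl]-1,3-oxazolidin-2-one | O=C1OC[C@@H](Cc2ccccc2)N1C(=O)COCc1ccccc1 | intermediate
13 | sodium (Z)-enolate of 12 (sodium enolate) | O=C1OC[C@@H](Cc2ccccc2)N1/C(O[Na])=C/OCc1ccccc1 | intermediate
14 | (4R)-4-benzyl-3-[(2S)-2-(benzyloxy)-3-[2,4-bis(benzyloxy)-5-chlorophenyl]propanoyl]-1,3-oxazolidin-2-one | O=C1OC[C@@H](Cc2ccccc2)N1C(=O)[C@@H](OCc1ccccc1)Cc1cc(Cl)c(OCc2ccccc2)cc1OCc1ccccc1 | intermediate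
15 | (2S)-2-(benzyloxy)-3-[2,4-bis(benzyloxy)-5-chlorophenyl]-N-methoxy-N-methylpropanamide | CON(C)C(=O)[C@@H](OCc1ccccc1)Cc1cc(Cl)c(OCc2ccccc2)cc1OCc1ccccc1 | intermediate
16 | [4-(benzyloxy)-3-(methoxymethoxy)phenyl]lithium (aryllithium) | [Li]c1ccc(OCc2ccccc2)c(OCOC)c1 | intermediate
17 | lithium alkoxide of the tetrahedral adduct of 16 with 15 (lithium hemiaminal; new carbinol centre undefined) | CON(C)C(O[Li])(c1ccc(OCc2ccccc2)c(OCOC)c1)[C@@H](OCc1ccccc1)Cc1cc(Cl)c(OCc2ccccc2)cc1OCc1ccccc1 | intermediate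
18 | (2S)-2-(benzyloxy)-1-[4-(benzyloxy)-3-(methoxymethoxy)phenyl]-3-[2,4-bis(benzyloxy)-5-chlorophenyl]propan-1-one | O=C(c1ccc(OCc2ccccc2)c(OCOC)c1)[C@@H](OCc1ccccc1)Cc1cc(Cl)c(OCc2ccccc2)cc1OCc1ccccc1 | intermediate
19 | (1R,2S)-2-(benzyloxy)-1-[4-(benzyloxy)-3-(methoxymethoxy)phenyl]-3-[2,4-bis(benzyloxy)-5-chlorophenyl]propan-1-ol | O[C@H](c1ccc(OCc2ccccc2)c(OCOC)c1)[C@@H](OCc1ccccc1)Cc1cc(Cl)c(OCc2ccccc2)cc1OCc1ccccc1 | intermediate
20 | lithium alkoxide of 19 with the ring A aryne across C8–C8a (aryne) | [Li]O[C@H](c1ccc(OCc2ccccc2)c(OCOC)c1)[C@@H](OCc1ccccc1)CC1=C(OCc2ccccc2)C=C(OCc2ccccc2)C#C1 | intermediate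
21 | 8-lithio derivative of 22 (C8 aryllithium) | COCOc1cc(ccc1OCc1ccccc1)[C@H]1Oc2c([Li])c(OCc3ccccc3)cc(OCc3ccccc3)c2C[C@@H]1OCc1ccccc1 | intermediate
22 | (2R,3S)-3,5,7-tris(benzyloxy)-2-[4-(benzyloxy)-3-(methoxymethoxy)phenyl]chromane | COCOc1cc(ccc1OCc1ccccc1)[C@H]1Oc2cc(OCc3ccccc3)cc(OCc3ccccc3)c2C[C@@H]1OCc1ccccc1 | intermediate
23 | 2-(benzyloxy)-5-[(2R,3S)-3,5,7-tris(benzyloxy)chroman-2-yl]phenol | Oc1cc(ccc1OCc1ccccc1)[C@H]1Oc2cc(OCc3ccccc3)cc(OCc3ccccc3)c2C[C@@H]1OCc1ccccc1 | intermediate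
24 | 3,4,5-tris(benzyloxy)benzoic acid | OC(=O)c1cc(OCc2ccccc2)c(OCc2ccccc2)c(OCc2ccccc2)c1 | starting material
25 | 2-(benzyloxy)-5-[(2R,3S)-3,5,7-tris(benzyloxy)chroman-2-yl]phenyl 3,4,5-tris(benzyloxy)benzoate | O=C(Oc1cc(ccc1OCc1ccccc1)[C@H]1Oc2cc(OCc3ccccc3)cc(OCc3ccccc3)c2C[C@@H]1OCc1ccccc1)c1cc(OCc2ccccc2)c(OCc2ccccc2)c(OCc2ccccc2)c1 | intermediate
26 | target, (2R,3S) | O=C(Oc1cc([C@H]2Oc3cc(O)cc(O)c3C[C@@H]2O)ccc1O)c1cc(O)c(O)c(O)c1 | target

**Count and risks**

Total step count: 14. Longest linear sequence: 11 steps (3, 4, 5, 7, 8, 9, 10, 11, 12, 13, 14).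

Steps most likely to fail:

Step 11. The base may be used up in reversible lithiation at C6–H between the two benzyloxy groups or at C2′–H beside the MOM ether. Benzylic ether positions may be metalated and rearrange, or the carbinol C–H may transfer hydride to the aryne, so that ring C does not close. The fallback moves the halogen to C8a and replaces the aryne by a metal-catalysed coupling; it sets out from 12. 1,3-Bis(benzyloxy)-5-bromobenzene F1 would be formylated (POCl3, DMF; Vilsmeier–Haack) to 2,4-bis(benzyloxy)-6-bromobenzaldehyde F2, reduced (NaBH4) to [2,4-bis(benzyloxy)-6-bromophenyl]methanol F3 and brominated (PBr3) to 1,5-bis(benzyloxy)-3-bromo-2-(bromomethyl)benzene F4. Alkylation of the sodium enolate 13 of 12 with F4 under the conditions of step 7 would give (4R)-4-benzyl-3-[(2S)-2-(benzyloxy)-3-[2,4-bis(benzyloxy)-6-bromophenyl]propanoyl]-1,3-oxazolidin-2-one F5. Aminolysis as in step 8 would give (2S)-2-(benzyloxy)-3-[2,4-bis(benzyloxy)-6-bromophenyl]-N-methoxy-N-methylpropanamide F6. Addition of aryllithium 16 at −78 °C would give (2S)-2-(benzyloxy)-1-[4-(benzyloxy)-3-(methoxymethoxy)phenyl]-3-[2,4-bis(benzyloxy)-6-bromophenyl]propan-1-one F7, and Zn(BH4)2 reduction would give (1R,2S)-2-(benzyloxy)-1-[4-(benzyloxy)-3-(methoxymethoxy)phenyl]-3-[2,4-bis(benzyloxy)-6-bromophenyl]propan-1-ol F8. Intramolecular Ullmann-type etherification of F8 (CuI, 1,10-phenanthroline, Cs2CO3, toluene, 110 °C) would close ring C through the same O1–C8a bond and come back to the route at 22.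

Step 8. The aluminium reagent may attack the ring carbonyl of the hindered imide (endocyclic cleavage, opening of the auxiliary) instead of the acyl carbonyl. The fallback sets out from 14: LiOH/H2O2 (THF/H2O, 0 °C), which is selective for the exocyclic carbonyl, would give (2S)-2-(benzyloxy)-3-[2,4-bis(benzyloxy)-5-chlorophenyl]propanoic acid F9. Amide coupling of F9 with N,O-dimethylhydroxylamine hydrochloride (EDC·HCl, HOBt, i-Pr2NEt, CH2Cl2) would come back to the route at 15.

Step 10. Facial selectivity may erode if zinc is held by the other ether oxygens and the five-membered chelate is not fully formed. The fallback adds the aryl group to an aldehyde under Felkin–Anh control instead of hydride to a ketone under chelation; it sets out from 15. Reduction with i-Bu2AlH (THF, −78 °C) would give (2S)-2-(benzyloxy)-3-[2,4-bis(benzyloxy)-5-chlorophenyl]propanal F10, used at once. Aryllithium 16 would be transmetalated with ClTi(OiPr)3 to [4-(benzyloxy)-3-(methoxymethoxy)phenyl]titanium triisopropoxide F11, which cannot chelate and should add to F10 anti to the benzyloxy group. This gives the same 1,2-anti alcohol and comes back to the route at 19.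

**Further compounds**

F1 | step 11 | 1,3-bis(benzyloxy)-5-bromobenzene | Brc1cc(OCc2ccccc2)cc(OCc2ccccc2)c1
F2 | step 11 | 2,4-bis(benzyloxy)-6-bromobenzaldehyde | O=Cc1c(Br)cc(OCc2ccccc2)cc1OCc1ccccc1
F3 | step 11 | [2,4-bis(benzyloxy)-6-bromophenyl]methanol | OCc1c(Br)cc(OCc2ccccc2)cc1OCc1ccccc1
F4 | step 11 | 1,5-bis(benzyloxy)-3-bromo-2-(bromomethyl)benzene | BrCc1c(Br)cc(OCc2ccccc2)cc1OCc1ccccc1
F5 | step 11 | (4R)-4-benzyl-3-[(2S)-2-(benzyloxy)-3-[2,4-bis(benzyloxy)-6-bromophenyl]propanoyl]-1,3-oxazolidin-2-one | O=C1OC[C@@H](Cc2ccccc2)N1C(=O)[C@@H](OCc1ccccc1)Cc1c(Br)cc(OCc2ccccc2)cc1OCc1ccccc1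
F6 | step 11 | (2S)-2-(benzyloxy)-3-[2,4-bis(benzyloxy)-6-bromophenyl]-N-methoxy-N-methylpropanamide | CON(C)C(=O)[C@@H](OCc1ccccc1)Cc1c(Br)cc(OCc2ccccc2)cc1OCc1ccccc1
F7 | step 11 | (2S)-2-(benzyloxy)-1-[4-(benzyloxy)-3-(methoxymethoxy)phenyl]-3-[2,4-bis(benzyloxy)-6-bromophenyl]propan-1-one | O=C(c1ccc(OCc2ccccc2)c(OCOC)c1)[C@@H](OCc1ccccc1)Cc1c(Br)cc(OCc2ccccc2)cc1OCc1ccccc1
F8 | step 11 | (1R,2S)-2-(benzyloxy)-1-[4-(benzyloxy)-3-(methoxymethoxy)phenyl]-3-[2,4-bis(benzyloxy)-6-bromophenyl]propan-1-ol | O[C@H](c1ccc(OCc2ccccc2)c(OCOC)c1)[C@@H](OCc1ccccc1)Cc1c(Br)cc(OCc2ccccc2)cc1OCc1ccccc1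
F9 | step 8 | (2S)-2-(benzyloxy)-3-[2,4-bis(benzyloxy)-5-chlorophenyl]propanoic acid | OC(=O)[C@@H](OCc1ccccc1)Cc1cc(Cl)c(OCc2ccccc2)cc1OCc1ccccc1
F10 | step 10 | (2S)-2-(benzyloxy)-3-[2,4-bis(benzyloxy)-5-chlorophenyl]propanal | O=C[C@@H](OCc1ccccc1)Cc1cc(Cl)c(OCc2ccccc2)cc1OCc1ccccc1
F11 | step 10 | [4-(benzyloxy)-3-(methoxymethoxy)phenyl]titanium triisopropoxide | CC(C)O[Ti](OC(C)C)(OC(C)C)c1ccc(OCc2ccccc2)c(OCOC)c1
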